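**Retrosynthetic overview**

1. Numbering: amide carbonyl = C1, along the ansa chain to benzylic C15; benzene ring C16–C21 (C18 carries OH, C20 carries N). Target 32 ⇐ macrocycle 26 by hydroxyl-directed hydrogenation (sets C14), O-methylation, C7 carbamoylation and desilylation.
2. Enabling feature: the array C12(O)–C13H2–C14H(CH3)–C15H2–benzene ring is the hydrogenated form of an aryl-conjugated homoallylic alcohol ArCH=C(CH3)–CH2–CH(OH), the retron of a reductive union of a 1-arylpropyne with a terminal epoxide.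
3. Key disconnection C13–C14: the 19-membered ansa ring of 26 is closed from seco alkyne–epoxide 24 by a nickel-catalysed reductive alkyne–epoxide macrocyclisation. That one operation makes the ring, the C13–C14 bond, the free C12 carbinol (director for C14, later the methyl ether) and the E-C14=C15 alkene.
4. 24 ⇐ B-alkyl Suzuki–Miyaura union (C3–C4) of epoxide 15 with iodoacrylanilide 22. 15 ⇐ (S)-glyceraldehyde acetonide by two Z-crotylborations (C10–C11 substrate-controlled, C6–C7 catalyst-controlled) and a Wittig enal. 22 ⇐ 3-amino-5-bromophenol, propyne and (E)-3-iodo-2-methylacrylic acid.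
5. Ring order: the benzene ring is bought; the 19-membered ring is formed in the key step (dioxolane and oxirane are temporary rings).

Key step: step 13

Remark: aldehyde 1 and acid 20 are taken as catalogue compounds; 1 is used freshly distilled because it oligomerises and racemises on storage.

**Route**

Step 1
Reactants: 1 (S)-glyceraldehyde acetonide; 2 (Z)-crotylboronic acid pinacol ester
Product: 4 (1R,2S)-1-[(4S)-2,2-dimethyl-1,3-dioxolan-4-yl]-2-methylbut-3-en-1-ol, via O-boryl adduct 3 (not isolated)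
Conditions: CH2Cl2, 4 Å MS, rt; then H2O work-up
Reagents that add atoms: none
Why: Uncatalysed allylboration through a closed six-membered chair transition state, in which the Z-boronate sets the C10 methyl and C11 hydroxyl syn and the α-alkoxy aldehyde is attacked anti to the dioxolane oxygen (non-chelated 1,2-anti preference, reinforced for Z-crotyl reagents by a syn-pentane clash in the competing mode), so C11 (R) is set from the bought C12 centre.

Step 2
Reactants: 4 homoallylic alcohol
Product: 5 C11 triisopropylsilyl ether of 4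
Conditions: TIPSOTf, 2,6-lutidine, CH2Cl2, −78 → 0 °C
Reagents that add atoms: triisopropylsilyl triflate CC(C)[Si](C(C)C)(C(C)C)OS(=O)(=O)C(F)(F)F
Why: Silyl triflate silylation of a hindered secondary alcohol; TIPS is chosen to outlast the later TBS ether and to resist 1,2-silyl migration.

Step 3
Reactants: 5 silyl ether
Product: 7 (2R,3R)-3-[(4S)-2,2-dimethyl-1,3-dioxolan-4-yl]-2-methyl-3-[(triisopropylsilyl)oxy]propanal, via ozonide 6 (not isolated)
Conditions: O3, CH2Cl2, −78 °C; then PPh3, −78 °C → rt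
Reagents that add atoms: ozone [O-][O+]=O
Why: Ozonolysis of the only alkene through the 1,2,4-trioxolane and reductive work-up; the α-methyl aldehyde is used at once to avoid epimerisation at C10.

Step 4
Reactants: 7 aldehyde; 8 2-(triphenylphosphoranylidene)propanal
Product: 9 (2E,4S,5R)-5-[(4S)-2,2-dimethyl-1,3-dioxolan-4-yl]-2,4-dimethyl-5-[(triisopropylsilyl)oxy]pent-2-enal
Conditions: toluene, 90 °C
Reagents that add atoms: none
Why: Wittig olefination with a stabilised α-methyl ylide should give the E-trisubstituted enal (C8=C9) under non-basic conditions that leave C10 intact.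

Step 5
Reactants: 9 enal; 2 (Z)-crotylboronic acid pinacol ester
Product: 11 (3S,4R,5E,7S,8R)-8-[(4S)-2,2-dimethyl-1,3-dioxolan-4-yl]-3,5,7-trimethyl-8-[(triisopropylsilyl)oxy]octa-1,5-dien-4-ol, via O-boryl adduct 10 (not isolated)
Conditions: (R)-TRIP [(R)-3,3′-bis(2,4,6-triisopropylphenyl)-1,1′-binaphthyl-2,2′-diyl hydrogen phosphate] (5 mol %), toluene, 4 Å MS, −30 °C → rt; then H2O work-up
Reagents that add atoms: none
Why: Chiral phosphoric acid-catalysed crotylboration through a closed chair transition state, in which the Z-boronate gives the C6/C7 syn pair and the (R)-acid is expected to direct attack to the Re face of the enal (7R, 6S), the remote C10/C11 centres having little influence.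

Step 6
Reactants: 11 allylic alcohol
Product: 12 C7 tert-butyldimethylsilyl ether of 11
Conditions: TBSOTf, 2,6-lutidine, CH2Cl2, −78 °C
Reagents that add atoms: tert-butyldimethylsilyl triflate CC(C)(C)[Si](C)(C)OS(=O)(=O)C(F)(F)F
Why: Silyl triflate protection of the allylic C7 alcohol as the TBS ether, the group that is later removed selectively before carbamoylation.

Step 7
Reactants: 12 bis-silyl ether acetonide
Product: 13 (2S,3R,4S,5E,7R,8S)-7-[(tert-butyldimethylsilyl)oxy]-4,6,8-trimethyl-3-[(triisopropylsilyl)oxy]deca-5,9-diene-1,2-diol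
Conditions: CuCl2·2H2O, MeCN, 0 °C → rt
Reagents that add atoms: none
Why: Mild Lewis acid hydrolysis should cleave the terminal isopropylidene acetal selectively while the secondary TBS and TIPS ethers are retained.

Step 8
Reactants: 13 diol
Product: 15 terminal (S)-epoxide, via primary tosylate 14 (not isolated)
Conditions: TsCl, Et3N, Bu2SnO (cat.), CH2Cl2, 0 °C → rt; then K2CO3, MeOH, 0 °C
Reagents that add atoms: none
Why: Tin-catalysed selective sulfonylation of the primary hydroxyl followed by intramolecular Williamson closure (3-exo-tet) gives the terminal epoxide with C12 untouched (S retained).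

Step 9
Reactants: 16 3-amino-5-bromophenol
Product: 17 3-bromo-5-[(triisopropylsilyl)oxy]aniline
Conditions: TIPSCl, imidazole, DMF, rt
Reagents that add atoms: triisopropylsilyl chloride CC(C)[Si](Cl)(C(C)C)C(C)C
Why: Chemoselective O-silylation of the phenol in the presence of the less reactive aniline nitrogen.

Step 10
Reactants: 17 aryl bromide; 18 propyne
Product: 19 3-(prop-1-yn-1-yl)-5-[(triisopropylsilyl)oxy]aniline
Conditions: Pd(PPh3)2Cl2 (cat.), CuI (copper iodide, cat.), Et3N, DMF, sealed tube, 60 °C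
Reagents that add atoms: none
Why: Sonogashira coupling installs C14, C15 and the future C14 methyl group as a 1-arylpropyne.

Step 11
Reactants: 20 (E)-3-iodo-2-methylprop-2-enoic acid; 19 aminoaryl alkyne
Product: 22 (2E)-3-iodo-2-methyl-N-{3-(prop-1-yn-1-yl)-5-[(triisopropylsilyl)oxy]phenyl}prop-2-enamide, via acid chloride 21 (not isolated)
Conditions: (COCl)2, DMF (cat.), CH2Cl2, 0 °C → rt; then 19, pyridine, CH2Cl2, 0 °C
Reagents that add atoms: none
Why: Acid chloride formation and N-acylation of the aniline, with the E-iodoalkene geometry retained.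

Step 12
Reactants: 15 epoxide; 22 iodoacrylanilide
Product: 24 seco alkyne–epoxide amide, via alkylborane 23 (not isolated)
Conditions: 9-BBN, THF, rt; then aq. K3PO4, 22, PdCl2(dppf) (cat.), AsPh3 (cat.), DMF, rt
Reagents that add atoms: none
Why: Regioselective hydroboration of the monosubstituted alkene by 9-BBN (trisubstituted alkene and epoxide untouched) and B-alkyl Suzuki–Miyaura coupling with the E-vinyl iodide, with retention of geometry, should forge C3–C4 and the E-C2=C3 unit.

Step 13
Reactants: 24 seco alkyne–epoxide amide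
Product: 26 19-membered ansa lactam with 12-hydroxyl and E-C14=C15, via diethylborinate 25 (not isolated)
Conditions: Ni(cod)2 (20 mol %), PBu3 (40 mol %), Et3B (3 equiv), THF/toluene, slow addition of 24 at high dilution, rt → 45 °C; aqueous work-up
Reagents that add atoms: none
Why: Zerovalent nickel bound to the aryl alkyne engages the Et3B-activated epoxide at its terminal carbon C13 to give an oxanickelacycle, which Et3B opens by ethyl transfer; β-hydride elimination and C15–H reductive elimination then release the homoallylic borinate, so C13–C14 forms by net syn-addition of H and alkyl across the alkyne. The reaction type is the nickel-catalysed reductive coupling of alkynes with epoxides, precedented for 1-arylpropynes with monosubstituted epoxides and as a ring-closing reaction that gives macrocycles. The 19-membered ring closes in endo mode at both partners (endo-dig at the alkyne; attack at the distal terminal epoxide carbon, so that both epoxide carbons end up in the ring). No new tetrahedral stereocentre is formed: C12 is not touched and keeps its S configuration, and the E geometry of C14=C15 follows from the syn-addition. The step needs alkyne regioselectivity (C–C at the methyl-bearing carbon, secured by the aryl group that stabilises nickel at C15), epoxide regioselectivity (secured by the unhindered CH2 terminus) and ring closure over oligomerisation (favoured by slow addition at high dilution and by the rigid E-olefin and anilide segments of the chain); the trisubstituted alkenes, the silyl ethers and the secondary amide are not substrates for this catalyst.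

Step 14
Reactants: 26 macrocyclic homoallylic alcohol
Product: 27 14,15-dihydro macrocycle with (14R)-methyl
Conditions: [Rh(nbd)(dppb)]BF4 (10 mol %), H2 (50 bar), CH2Cl2, rt
Reagents that add atoms: none
Why: Hydroxyl-directed hydrogenation with a cationic rhodium diphosphine catalyst, in which the C12 hydroxyl and the C14=C15 alkene chelate the metal with the C11 substituent anti to C14, so that H2 should add to the face giving the 12,14-anti isomer (14R), while the unbound trisubstituted C8=C9 and the conjugated C2=C3 alkenes stay untouched.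

Step 15
Reactants: 27 C12 alcohol
Product: 28 C12 methyl ether
Conditions: TMSCHN2 (in portions), aq. HBF4 (cat.), CH2Cl2, 0 °C
Reagents that add atoms: trimethylsilyldiazomethane C[Si](C)(C)C=[N+]=[N-]
Why: Acid-catalysed methyl transfer from a diazoalkane to the hydroxyl group, conditions under which the weakly acidic and weakly nucleophilic anilide is not expected to be alkylated.

Step 16
Reactants: 28 methyl ether
Product: 29 C7 alcohol
Conditions: HF·pyridine, pyridine, THF, 0 °C → rt
Reagents that add atoms: none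
Why: Buffered fluoride desilylation should distinguish the secondary TBS ether from the bulkier secondary TIPS ether and the aryl TIPS ether.

Step 17
Reactants: 29 C7 alcohol
Product: 31 C7 primary carbamate, via trichloroacetyl carbamate 30 (not isolated)
Conditions: Cl3CC(O)NCO, CH2Cl2, 0 °C; then neutral Al2O3, rt
Reagents that add atoms: trichloroacetyl isocyanate O=C=NC(=O)C(Cl)(Cl)Cl
Why: Carbamoylation of the only free hydroxyl with trichloroacetyl isocyanate, followed by hydrolytic loss of the trichloroacetyl group on alumina, gives the primary carbamate.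

Step 18
Reactants: 31 bis-TIPS carbamate
Product: 32 CNP0247621.1
Conditions: TBAF, AcOH, THF, rt → 40 °C
Reagents that add atoms: none
Why: Buffered fluoride should cleave the aryl and the hindered secondary TIPS ethers without touching the carbamate, the E-alkenes or the stereocentres.

**Compound list**

1 | (4S)-2,2-dimethyl-1,3-dioxolane-4-carbaldehyde [(S)-glyceraldehyde acetonide] | O=C[C@@H]1COC(C)(C)O1 | starting material
2 | 2-[(2Z)-but-2-en-1-yl]-4,4,5,5-tetramethyl-1,3,2-dioxaborolane [(Z)-crotylboronic acid pinacol ester] | C/C=C\CB1OC(C)(C)C(C)(C)O1 | starting material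
3 | O-(pinacolatoboryl) ether of 4 (formed in the flask) | C=C[C@H](C)[C@@H](OB1OC(C)(C)C(C)(C)O1)[C@@H]2COC(C)(C)O2 | intermediate
4 | (1R,2S)-1-[(4S)-2,2-dimethyl-1,3-dioxolan-4-yl]-2-methylbut-3-en-1-ol | C=C[C@H](C)[C@@H](O)[C@@H]1COC(C)(C)O1 | intermediate
5 | {[(1R,2S)-1-[(4S)-2,2-dimethyl-1,3-dioxolan-4-yl]-2-methylbut-3-en-1-yl]oxy}tri(propan-2-yl)silane | C=C[C@H](C)[C@@H](O[Si](C(C)C)(C(C)C)C(C)C)[C@@H]1COC(C)(C)O1 | intermediate
6 | 1,2,4-trioxolane (ozonide) of 5 (formed in the flask; mixture at the trioxolane carbon) | C1OOC(O1)[C@H](C)[C@@H](O[Si](C(C)C)(C(C)C)C(C)C)[C@@H]2COC(C)(C)O2 | intermediate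
7 | (2R,3R)-3-[(4S)-2,2-dimethyl-1,3-dioxolan-4-yl]-2-methyl-3-[(triisopropylsilyl)oxy]propanal | O=C[C@H](C)[C@@H](O[Si](C(C)C)(C(C)C)C(C)C)[C@@H]1COC(C)(C)O1 | intermediate
8 | 2-(triphenylphosphoranylidene)propanal | CC(C=O)=P(c1ccccc1)(c1ccccc1)c1ccccc1 | starting material
9 | (2E,4S,5R)-5-[(4S)-2,2-dimethyl-1,3-dioxolan-4-yl]-2,4-dimethyl-5-[(triisopropylsilyl)oxy]pent-2-enal | O=C/C(C)=C/[C@H](C)[C@@H](O[Si](C(C)C)(C(C)C)C(C)C)[C@@H]1COC(C)(C)O1 | intermediate
10 | O-(pinacolatoboryl) ether of 11 (formed in the flask) | C=C[C@H](C)[C@@H](OB1OC(C)(C)C(C)(C)O1)/C(C)=C/[C@H](C)[C@@H](O[Si](C(C)C)(C(C)C)C(C)C)[C@@H]2COC(C)(C)O2 | intermediate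
11 | (3S,4R,5E,7S,8R)-8-[(4S)-2,2-dimethyl-1,3-dioxolan-4-yl]-3,5,7-trimethyl-8-[(triisopropylsilyl)oxy]octa-1,5-dien-4-ol | C=C[C@H](C)[C@@H](O)/C(C)=C/[C@H](C)[C@@H](O[Si](C(C)C)(C(C)C)C(C)C)[C@@H]1COC(C)(C)O1 | intermediate
12 | tert-butyl{[(3S,4R,5E,7S,8R)-8-[(4S)-2,2-dimethyl-1,3-dioxolan-4-yl]-3,5,7-trimethyl-8-[(triisopropylsilyl)oxy]octa-1,5-dien-4-yl]oxy}dimethylsilane | C=C[C@H](C)[C@@H](O[Si](C)(C)C(C)(C)C)/C(C)=C/[C@H](C)[C@@H](O[Si](C(C)C)(C(C)C)C(C)C)[C@@H]1COC(C)(C)O1 | intermediate
13 | (2S,3R,4S,5E,7R,8S)-7-[(tert-butyldimethylsilyl)oxy]-4,6,8-trimethyl-3-[(triisopropylsilyl)oxy]deca-5,9-diene-1,2-diol | C=C[C@H](C)[C@@H](O[Si](C)(C)C(C)(C)C)/C(C)=C/[C@H](C)[C@@H](O[Si](C(C)C)(C(C)C)C(C)C)[C@@H](O)CO | intermediate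
14 | 1-O-(4-methylbenzenesulfonyl) derivative of 13 (formed in the flask) | C=C[C@H](C)[C@@H](O[Si](C)(C)C(C)(C)C)/C(C)=C/[C@H](C)[C@@H](O[Si](C(C)C)(C(C)C)C(C)C)[C@@H](O)COS(=O)(=O)c1ccc(C)cc1 | intermediate
15 | tert-butyl{[(3S,4R,5E,7S,8R)-3,5,7-trimethyl-8-[(2S)-oxiran-2-yl]-8-[(triisopropylsilyl)oxy]octa-1,5-dien-4-yl]oxy}dimethylsilane | C=C[C@H](C)[C@@H](O[Si](C)(C)C(C)(C)C)/C(C)=C/[C@H](C)[C@@H](O[Si](C(C)C)(C(C)C)C(C)C)[C@@H]1CO1 | intermediate
16 | 3-amino-5-bromophenol | Nc1cc(O)cc(Br)c1 | starting material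
17 | 3-bromo-5-[(triisopropylsilyl)oxy]aniline | Nc1cc(O[Si](C(C)C)(C(C)C)C(C)C)cc(Br)c1 | intermediate
18 | propyne | CC#C | starting material
19 | 3-(prop-1-yn-1-yl)-5-[(triisopropylsilyl)oxy]aniline | CC#Cc1cc(N)cc(O[Si](C(C)C)(C(C)C)C(C)C)c1 | intermediate
20 | (2E)-3-iodo-2-methylprop-2-enoic acid | OC(=O)/C(C)=C/I | starting material
21 | (2E)-3-iodo-2-methylprop-2-enoyl chloride (formed in the flask) | ClC(=O)/C(C)=C/I | intermediate
22 | (2E)-3-iodo-2-methyl-N-{3-(prop-1-yn-1-yl)-5-[(triisopropylsilyl)oxy]phenyl}prop-2-enamide | O=C(Nc1cc(O[Si](C(C)C)(C(C)C)C(C)C)cc(C#CC)c1)/C(C)=C/I | intermediate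
23 | B-alkyl-9-borabicyclo[3.3.1]nonane from 15, boron on the former terminal alkene carbon (C4) (formed in the flask) | B1(CC[C@H](C)[C@@H](O[Si](C)(C)C(C)(C)C)/C(C)=C/[C@H](C)[C@@H](O[Si](C(C)C)(C(C)C)C(C)C)[C@@H]2CO2)C3CCCC1CCC3 | intermediate
24 | (2E,6S,7R,8E,10S,11R)-7-[(tert-butyldimethylsilyl)oxy]-2,6,8,10-tetramethyl-11-[(2S)-oxiran-2-yl]-N-{3-(prop-1-yn-1-yl)-5-[(triisopropylsilyl)oxy]phenyl}-11-[(triisopropylsilyl)oxy]undeca-2,8-dienamide | CC#Cc1cc(O[Si](C(C)C)(C(C)C)C(C)C)cc(c1)NC(=O)/C(C)=C/CC[C@H](C)[C@@H](O[Si](C)(C)C(C)(C)C)/C(C)=C/[C@H](C)[C@@H](O[Si](C(C)C)(C(C)C)C(C)C)[C@@H]1CO1 | intermediate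
25 | 12-O-diethylboryl ether of 26 (formed in the flask) | C/C1=C\c2cc(O[Si](C(C)C)(C(C)C)C(C)C)cc(c2)NC(=O)/C(C)=C/CC[C@H](C)[C@@H](O[Si](C)(C)C(C)(C)C)/C(C)=C/[C@H](C)[C@@H](O[Si](C(C)C)(C(C)C)C(C)C)[C@@H](OB(CC)CC)C1 | intermediate
26 | 19-membered ansa lactam (ring C1–C15, C16, C21, C20, N): (2E,8E,14E)-triene; methyls on C2, C6 (S), C8, C10 (S), C14; 7-OTBS (7R); 11-OTIPS (11R); 12-OH (12S); 18-OTIPS | C/C1=C\c2cc(O[Si](C(C)C)(C(C)C)C(C)C)cc(c2)NC(=O)/C(C)=C/CC[C@H](C)[C@@H](O[Si](C)(C)C(C)(C)C)/C(C)=C/[C@H](C)[C@@H](O[Si](C(C)C)(C(C)C)C(C)C)[C@@H](O)C1 | intermediate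
27 | 14,15-dihydro derivative of 26 with (14R)-methyl; (2E,8E)-diene; other groups as in 26 | C[C@@H]1Cc2cc(O[Si](C(C)C)(C(C)C)C(C)C)cc(c2)NC(=O)/C(C)=C/CC[C@H](C)[C@@H](O[Si](C)(C)C(C)(C)C)/C(C)=C/[C@H](C)[C@@H](O[Si](C(C)C)(C(C)C)C(C)C)[C@@H](O)C1 | intermediate
28 | (12S)-12-O-methyl ether of 27 | C[C@@H]1Cc2cc(O[Si](C(C)C)(C(C)C)C(C)C)cc(c2)NC(=O)/C(C)=C/CC[C@H](C)[C@@H](O[Si](C)(C)C(C)(C)C)/C(C)=C/[C@H](C)[C@@H](O[Si](C(C)C)(C(C)C)C(C)C)[C@@H](OC)C1 | intermediate
29 | (7R)-7-hydroxy compound (28 without the TBS group; 11-OTIPS and 18-OTIPS retained) | C[C@@H]1Cc2cc(O[Si](C(C)C)(C(C)C)C(C)C)cc(c2)NC(=O)/C(C)=C/CC[C@H](C)[C@@H](O)/C(C)=C/[C@H](C)[C@@H](O[Si](C(C)C)(C(C)C)C(C)C)[C@@H](OC)C1 | intermediate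
30 | 7-O-[N-(trichloroacetyl)carbamoyl] derivative of 29 (formed in the flask) | C[C@@H]1Cc2cc(O[Si](C(C)C)(C(C)C)C(C)C)cc(c2)NC(=O)/C(C)=C/CC[C@H](C)[C@@H](OC(=O)NC(=O)C(Cl)(Cl)Cl)/C(C)=C/[C@H](C)[C@@H](O[Si](C(C)C)(C(C)C)C(C)C)[C@@H](OC)C1 | intermediate
31 | 7-O-carbamoyl derivative of 29 (11-OTIPS and 18-OTIPS retained) | C[C@@H]1Cc2cc(O[Si](C(C)C)(C(C)C)C(C)C)cc(c2)NC(=O)/C(C)=C/CC[C@H](C)[C@@H](OC(N)=O)/C(C)=C/[C@H](C)[C@@H](O[Si](C(C)C)(C(C)C)C(C)C)[C@@H](OC)C1 | intermediate
32 | CNP0247621.1: 19-membered ansa lactam, (2E,8E), (6S,7R,10S,11R,12S,14R), 7-O-carbamate, 11-OH, 12-OMe, 18-OH | CO[C@H]1C[C@H](C)Cc2cc(O)cc(c2)NC(=O)/C(C)=C/CC[C@H](C)[C@@H](OC(N)=O)/C(C)=C/[C@H](C)[C@H]1O | target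

**Step count and risks**

Total step count: 18. Longest linear sequence: 15 steps (steps 1–8 and 12–18).

Steps most likely to fail:

1. Step 13. At the dilution needed for ring closure, activation of the epoxide may be too slow, so that nickel-mediated oligomerisation of the aryl alkyne or reductive opening and isomerisation of the epoxide take over. Fallback, setting out from 15 and 19 and returning to the route at 26: the C13–C14 bond is made first, intermolecularly and at high concentration, by the same nickel-catalysed reductive coupling of the 1-arylpropyne with the terminal epoxide (Ni(cod)2, PBu3, Et3B), which gives the borinate F1 and after work-up the amino homoallylic alcohol F2. Acylation of the aniline nitrogen with acid chloride 21 (made from 20 as in step 11) gives the iodoacrylamide F3. Excess 9-BBN converts the terminal alkene and the free hydroxyl into the bis-borane F4, and an intramolecular B-alkyl Suzuki–Miyaura coupling (PdCl2(dppf), AsPh3, aq. Cs2CO3, DMF/THF, high dilution) closes the 19-membered ring at C3–C4 and frees the C12 hydroxyl to give 26.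

2. Step 14. A single carbinol in a flexible 19-membered ring may give insufficient facial bias at C14, or prolonged exposure may lead to alkene migration or reduction at C8=C9. Fallback, setting out from 26 and returning at 28: 26 is first O-methylated as in step 15 to the methyl ether F5, which removes the directing group. The C14=C15 bond is then reduced under catalyst control with a chiral iridium N,P complex, [Ir(cod)(t-Bu-PHOX)]B[C6H3(CF3)2]4 (ligand antipode chosen by screening), H2, CH2Cl2, a catalyst class established for unfunctionalised trisubstituted aryl alkenes. This gives 28 directly.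

3. Step 15. The hindered C12 carbinol may convert incompletely, with competing alkylation of the lactam carbonyl oxygen or acid-induced loss of a silyl ether. Fallback, setting out from 27 and returning at 28: a two-stage methylation that avoids electrophilic methyl donors and acid. Pummerer-type etherification (DMSO, Ac2O, AcOH, rt) gives the methylthiomethyl ether F6, and reductive C–S cleavage with deactivated Raney Ni (acetone-washed, EtOH, rt) gives the methyl ether 28.

**Further compounds**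

F1 | step 13 | 12-O-diethylboryl ether of F2 (formed in the flask) | C=C[C@H](C)[C@@H](O[Si](C)(C)C(C)(C)C)/C(C)=C/[C@H](C)[C@@H](O[Si](C(C)C)(C(C)C)C(C)C)[C@@H](OB(CC)CC)C/C(C)=C/c1cc(N)cc(O[Si](C(C)C)(C(C)C)C(C)C)c1
F2 | step 13 | acyclic amino homoallylic alcohol: 15 joined at its epoxide CH2 to the methyl-bearing alkyne carbon of 19, (E)-ArCH=C(CH3)CH2CH(OH), 12S | C=C[C@H](C)[C@@H](O[Si](C)(C)C(C)(C)C)/C(C)=C/[C@H](C)[C@@H](O[Si](C(C)C)(C(C)C)C(C)C)[C@@H](O)C/C(C)=C/c1cc(N)cc(O[Si](C(C)C)(C(C)C)C(C)C)c1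
F3 | step 13 | N-[(2E)-3-iodo-2-methylprop-2-enoyl] derivative of F2 | C=C[C@H](C)[C@@H](O[Si](C)(C)C(C)(C)C)/C(C)=C/[C@H](C)[C@@H](O[Si](C(C)C)(C(C)C)C(C)C)[C@@H](O)C/C(C)=C/c1cc(NC(=O)/C(C)=C/I)cc(O[Si](C(C)C)(C(C)C)C(C)C)c1
F4 | step 13 | bis-borane from F3: B-alkyl-9-BBN at the former terminal alkene carbon and O-(9-BBN) borinate at C12 (formed in the flask) | B1(CC[C@H](C)[C@@H](O[Si](C)(C)C(C)(C)C)/C(C)=C/[C@H](C)[C@@H](O[Si](C(C)C)(C(C)C)C(C)C)[C@@H](OB2C3CCCC2CCC3)C/C(C)=C/c4cc(NC(=O)/C(C)=C/I)cc(O[Si](C(C)C)(C(C)C)C(C)C)c4)C5CCCC1CCC5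
F5 | step 14 | (12S)-12-O-methyl ether of 26 (E-C14=C15 retained) | C/C1=C\c2cc(O[Si](C(C)C)(C(C)C)C(C)C)cc(c2)NC(=O)/C(C)=C/CC[C@H](C)[C@@H](O[Si](C)(C)C(C)(C)C)/C(C)=C/[C@H](C)[C@@H](O[Si](C(C)C)(C(C)C)C(C)C)[C@@H](OC)C1
F6 | step 15 | 12-O-(methylthiomethyl) ether of 27 | C[C@@H]1Cc2cc(O[Si](C(C)C)(C(C)C)C(C)C)cc(c2)NC(=O)/C(C)=C/CC[C@H](C)[C@@H](O[Si](C)(C)C(C)(C)C)/C(C)=C/[C@H](C)[C@@H](O[Si](C(C)C)(C(C)C)C(C)C)[C@@H](OCSC)C1
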